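The route cuts the seven-membered ring at C7–C8 and C1–C10, pairing a 2-oxygenated diene (C7=C6–C5=C1) with a three-carbon vinylcarbenoid (C8–C9–C10). The target invites this because that ring carries oxygen at C6, a carbon substituent at C8 on the C8–C9 edge, and the quaternary C1 shared with the five-membered ring. One operation, rhodium-catalysed cyclopropanation followed by Cope rearrangement, closes the ring, forms both bonds and sets C1. Its precursors are 2-(1-ethoxyvinyl)-3-methylcyclopent-2-en-1-one and methyl 2-diazobut-3-enoate. The oxirane, which is cis-fused, is made last by direct face-selective epoxidation.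

Key step: step 4

Numbering (daucane): C1 is the quaternary carbon with the angular methyl, then C2, C3, C4 (isopropyl carbinol), C5 (ring-fusion CH), C6 (ester carbon), C7, C8 (methyl), C9, C10; β is the face of the C1 methyl, α the opposite face.

Structural remark: the target is (1R,4R,5S,6R,8R,9S). The 4-OH, the 6-acyloxy group and both methyls are β; H5 and the oxirane oxygen are α; the ring fusion is trans. The oxirane is necessarily cis-fused to the seven-membered ring, so it is installed by direct oxygen transfer to C8=C9; closure of a syn-diol monosulfonate cannot give a cis-fused ring oxirane.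

Assumption: the sense of induction in step 4 follows the usual facial model for donor/acceptor carbenoids with this prolinate catalyst family, which points to the (S)-catalyst for (1R); if a first batch showed the opposite sign, Rh2(R-DOSP)4 would be substituted with no other change.

Step 1
Reactants: 1 3-methylcyclopent-2-en-1-one
Product: 2 2-iodo-3-methylcyclopent-2-en-1-one
Conditions: I2, pyridine, CH2Cl2, 0 °C → rt
Reagents that add atoms: iodine, [I][I]
Why: α-Iodination of an enone by conjugate addition of pyridine, iodination of the resulting enolate and elimination (Baylis–Hillman-type α-halogenation), which the β-methyl only slows.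

Step 2
Reactants: 2 2-iodo-3-methylcyclopent-2-en-1-one; 3 tributyl(1-ethoxyvinyl)stannane
Product: 4 2-(1-ethoxyvinyl)-3-methylcyclopent-2-en-1-one
Conditions: Pd(PPh3)4 (5 mol %), CuI (10 mol %), DMF, 60 °C; Et3N-washed silica
Reagents that add atoms: none
Why: Stille coupling, in which the α-iodoenone adds readily to zerovalent palladium and CuI speeds transmetallation of the hindered α-alkoxyvinyl stannane, with base-washed silica keeping the enol ether intact.

Step 3
Reactants: 5 methyl but-3-enoate
Product: 6 methyl 2-diazobut-3-enoate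
Conditions: 4-acetamidobenzenesulfonyl azide, DBU, MeCN, 0 °C; used at once as a cold pentane solution
Reagents that add atoms: 4-acetamidobenzenesulfonyl azide, CC(=O)Nc1ccc(cc1)S(=O)(=O)N=[N+]=[N-]
Why: Regitz diazo transfer to the CH2 activated by both ester and vinyl group; the product is kept cold and used directly because vinyldiazoacetates cyclise to pyrazoles on standing.

Step 4
Reactants: 4 2-(1-ethoxyvinyl)-3-methylcyclopent-2-en-1-one; 6 methyl 2-diazobut-3-enoate
Product: 8 methyl (8aR)-4-ethoxy-8a-methyl-3-oxo-1,2,3,5,8,8a-hexahydroazulene-6-carboxylate, via cis-divinylcyclopropane 7 (not isolated)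
Conditions: Rh2(S-DOSP)4 (1 mol %), 6 (2 equiv) added slowly, 2,2-dimethylbutane–toluene, −45 °C → rt; then toluene, 100 °C
Reagents that add atoms: none
Why: The dirhodium tetraprolinate converts 6 into a donor/acceptor vinylcarbenoid that cyclopropanates the ethoxyvinyl C6=C7 bond of 4, and the resulting cis-divinylcyclopropane 7 undergoes a [3,3]-sigmatropic (Cope) shift that joins C10 to C1 and breaks C6–C8; the closest known reaction type is the tandem cyclopropanation/Cope rearrangement of vinyldiazoacetates with dienes, a formal (4+3) cycloaddition. The seven-membered ring is closed in the sigmatropic step through a boat transition state, which needs the ethenyl and cyclopentenyl groups cis on the cyclopropane and leaves C5=C6(OEt) and C8=C9 where they are needed later. The C1 stereocentre is set by relay: the catalyst fixes the configuration of the cyclopropane (C8 and C6) and the boat geometry translates it into the face of C5=C1 that bonds to C10. Chemoselectivity rests on the ethoxyvinyl group being the only electron-rich alkene (the enone C=C is electron-poor and tetrasubstituted), and attack at the carbenoid carbon, not the vinyl terminus, is favoured by the hydrocarbon medium and the prolinate ligands. The C1 methyl must point inward in the boat, hence the heating; the C4 ketone should make heterolytic reopening of the alkoxy/ester-substituted cyclopropane less likely, which would otherwise erode the relay, and any trans isomer is expected to be funnelled through the cis isomer under the same heating.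

Step 5
Reactants: 8 methyl (8aR)-4-ethoxy-8a-methyl-3-oxo-1,2,3,5,8,8a-hexahydroazulene-6-carboxylate
Product: 10 (8aR)-4-ethoxy-6-(hydroxymethyl)-8a-methyl-3-(propan-2-yl)-1,2,3,5,8,8a-hexahydroazulen-3-ol (both C4 epimers), via carbinol ester 9 (not isolated)
Conditions: iPrMgCl, CeCl3, THF, −78 °C; then LiAlH4, −78 → 0 °C; aqueous NaOH work-up
Reagents that add atoms: isopropylmagnesium chloride, CC(C)[Mg]Cl
Why: Organocerium 1,2-addition to the vinylogous-ester carbonyl (low basicity suppresses enolisation and β-hydride reduction, and at −78 °C the enoate is left alone) followed by hydride reduction of the enoate to the primary allylic alcohol; C4 forms as both epimers, which is harmless because it becomes trigonal in step 6.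

Step 6
Reactants: 10 (8aR)-4-ethoxy-6-(hydroxymethyl)-8a-methyl-3-(propan-2-yl)-1,2,3,5,8,8a-hexahydroazulen-3-ol
Product: 13 (8aR)-6,8a-dimethyl-3-(propan-2-yl)-1,2,8,8a-tetrahydroazulen-4(5H)-one, via allylic mesylate 11 (not isolated), via methyl carbinol 12 (not isolated)
Conditions: MsCl, Et3N, THF, −30 °C; then LiBHEt3, −30 → 0 °C; then 1 M HCl, 0 °C
Reagents that add atoms: methanesulfonyl chloride, CS(=O)(=O)Cl (atoms held by 11 only); water, O
Why: Selective sulfonylation of the primary allylic hydroxyl, SN2 displacement by triethylborohydride to leave the C8 methyl, and Stork–Danheiser transposition on acidification (ionisation of the tertiary carbinol assisted by the enol ether, then hydrolysis) should deliver the C6 enone with C4=C5; no stereocentre is set, and the basic medium protects the acid-labile intermediates until the deliberate quench.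

Step 7
Reactants: 13 (8aR)-6,8a-dimethyl-3-(propan-2-yl)-1,2,8,8a-tetrahydroazulen-4(5H)-one
Product: 14 (4R,8aR)-6,8a-dimethyl-3-(propan-2-yl)-1,2,4,5,8,8a-hexahydroazulen-4-ol (6β-hydroxyl in daucane numbering)
Conditions: (S)-2-methyl-CBS-oxazaborolidine (20 mol %), catecholborane, toluene, −78 °C
Reagents that add atoms: none
Why: Corey–Bakshi–Shibata reduction under reagent control: the fully substituted alkenyl carbon C5 acts as the large and the C7 methylene as the small carbonyl substituent, so the (S)-catalyst should give the (6R) alcohol with the hydroxyl on the β-face, while catecholborane at −78 °C leaves both alkenes untouched.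

Step 8
Reactants: 14 (4R,8aR)-6,8a-dimethyl-3-(propan-2-yl)-1,2,4,5,8,8a-hexahydroazulen-4-ol
Product: 15 (1R,4R,5S,6R)-4,5-epoxydauc-8-en-6-ol (4β,5β-oxirane, 6β-hydroxyl)
Conditions: VO(acac)2 (5 mol %), t-BuOOH, CH2Cl2, 0 °C → rt
Reagents that add atoms: tert-butyl hydroperoxide, CC(C)(C)OO
Why: Hydroxyl-directed vanadium-catalysed epoxidation: the vanadium alkoxide of the C6 hydroxyl passes the peroxide oxygen to the face of the allylic C4=C5 bond on which it sits, so the β-oxirane should result and C4 acquires its final C–O configuration, the merely homoallylic C8=C9 bond reacting far more slowly.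

Step 9
Reactants: 15 (1R,4R,5S,6R)-4,5-epoxydauc-8-en-6-ol
Product: 16 (1R,4R,5R)-4,5-epoxydauc-8-en-6-one (4β,5β-oxirane)
Conditions: Dess–Martin periodinane, NaHCO3, CH2Cl2, 0 °C → rt
Reagents that add atoms: none
Why: Dess–Martin oxidation of the secondary alcohol under buffered conditions, to which the tetrasubstituted oxirane and the alkene are inert.

Step 10
Reactants: 16 (1R,4R,5R)-4,5-epoxydauc-8-en-6-one
Product: 17 (1R,4R,5R)-4-hydroxydauc-8-en-6-one (4β-hydroxyl, 5α-H, trans ring fusion)
Conditions: SmI2, THF–MeOH, −78 °C
Reagents that add atoms: none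
Why: Samarium diiodide reductive cleavage of the α,β-epoxy ketone breaks only the C5–O bond, leaving the C4 oxygen β, and protonation of the chelated trivalent-samarium enolate at C5 is expected to give the 5α-H, trans-fused ketol, which should also be the epimer favoured at equilibrium (both ring-fusion bonds equatorial on the seven-membered ring, O–H···O=C hydrogen bond).

Step 11
Reactants: 17 (1R,4R,5R)-4-hydroxydauc-8-en-6-one
Product: 18 (1R,4R,5S,6R)-dauc-8-ene-4,6-diol (4β,6β-diol, 5α-H)
Conditions: LiBH(s-Bu)3, THF, −78 °C; then NaOH, H2O2, 0 °C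
Reagents that add atoms: none
Why: Bulky trialkylborohydride reduction under steric approach control: hydride should come in on the α-face, away from the syn-axial C1 methyl and from C4 on the neighbouring carbon, to give the axial 6β-alcohol (6R), the same sense in which such reagents turn 2-substituted cycloalkanones into cis-alcohols.

Step 12
Reactants: 18 (1R,4R,5S,6R)-dauc-8-ene-4,6-diol; 19 4-acetoxy-3-methoxybenzoic acid
Product: 20 (1R,4R,5S,6R)-4-hydroxydauc-8-en-6-yl 4-acetoxy-3-methoxybenzoate
Conditions: EDC·HCl, DMAP, CH2Cl2, rt → 40 °C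
Reagents that add atoms: none
Why: Carbodiimide/DMAP (Steglich) esterification acylates the secondary C6 hydroxyl while the tertiary C4 hydroxyl is too hindered to react and the acetyl group keeps the phenol from competing; no stereocentre is touched.

Step 13
Reactants: 20 (1R,4R,5S,6R)-4-hydroxydauc-8-en-6-yl 4-acetoxy-3-methoxybenzoate
Product: 21 (1R,4R,5S,6R,8R,9S)-8,9-epoxy-4-hydroxydaucan-6-yl 4-acetoxy-3-methoxybenzoate (8α,9α-oxirane)
Conditions: mCPBA, NaHCO3, CH2Cl2, 0 °C
Reagents that add atoms: 3-chloroperoxybenzoic acid, OOC(=O)c1cccc(Cl)c1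
Why: Prilezhaev epoxidation of the only alkene: the β-face of C8=C9 is screened by the two pseudoaxial groups on the flanking homoallylic carbons (C1 methyl, C6 benzoate), so oxygen should be delivered to the α-face to give the cis-fused (8R,9S) oxirane, with bicarbonate preventing transannular opening by the C4 hydroxyl.

Step 14
Reactants: 21 (1R,4R,5S,6R,8R,9S)-8,9-epoxy-4-hydroxydaucan-6-yl 4-acetoxy-3-methoxybenzoate
Product: 22 (1R,4R,5S,6R,8R,9S)-8,9-epoxy-4-hydroxydaucan-6-yl 4-hydroxy-3-methoxybenzoate (CNP0254293.2)
Conditions: pyrrolidine, CH2Cl2, 0 °C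
Reagents that add atoms: none
Why: Chemoselective aminolysis of the aryl acetate, which is far more electrophilic than the hindered alkyl benzoate, should free the phenol without touching the oxirane or the ester linkage.

Compound list
1 | 3-methylcyclopent-2-en-1-one | CC1=CC(=O)CC1 | starting material
2 | 2-iodo-3-methylcyclopent-2-en-1-one | CC1=C(I)C(=O)CC1 | intermediate
3 | tributyl(1-ethoxyvinyl)stannane | CCOC(=C)[Sn](CCCC)(CCCC)CCCC | starting material
4 | 2-(1-ethoxyvinyl)-3-methylcyclopent-2-en-1-one | CCOC(=C)C1=C(C)CCC1=O | intermediate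
5 | methyl but-3-enoate | COC(=O)CC=C | starting material
6 | methyl 2-diazobut-3-enoate | COC(=O)C(=[N+]=[N-])C=C | intermediate
7 | methyl (1S,2R)-2-ethoxy-1-ethenyl-2-(2-methyl-5-oxocyclopent-1-en-1-yl)cyclopropane-1-carboxylate (ethenyl and cyclopentenyl cis) | CCO[C@]1(C[C@@]1(C=C)C(=O)OC)C1=C(C)CCC1=O | intermediate (not isolated)
8 | methyl (8aR)-4-ethoxy-8a-methyl-3-oxo-1,2,3,5,8,8a-hexahydroazulene-6-carboxylate | COC(=O)C1=CC[C@@]2(C)CCC(=O)C2=C(OCC)C1 | intermediate
9 | methyl (8aR)-4-ethoxy-3-hydroxy-8a-methyl-3-(propan-2-yl)-1,2,3,5,8,8a-hexahydroazulene-6-carboxylate, as its alkoxide, both C4 epimers | COC(=O)C1=CC[C@@]2(C)CCC(O)(C(C)C)C2=C(OCC)C1 | intermediate (not isolated)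
10 | (8aR)-4-ethoxy-6-(hydroxymethyl)-8a-methyl-3-(propan-2-yl)-1,2,3,5,8,8a-hexahydroazulen-3-ol, both C4 epimers | OCC1=CC[C@@]2(C)CCC(O)(C(C)C)C2=C(OCC)C1 | intermediate
11 | primary methanesulfonate of 10 | CS(=O)(=O)OCC1=CC[C@@]2(C)CCC(O)(C(C)C)C2=C(OCC)C1 | intermediate (not isolated)
12 | (8aR)-4-ethoxy-6,8a-dimethyl-3-(propan-2-yl)-1,2,3,5,8,8a-hexahydroazulen-3-ol, both C4 epimers | CC1=CC[C@@]2(C)CCC(O)(C(C)C)C2=C(OCC)C1 | intermediate (not isolated)
13 | (8aR)-6,8a-dimethyl-3-(propan-2-yl)-1,2,8,8a-tetrahydroazulen-4(5H)-one, i.e. (1R)-dauca-4,8-dien-6-one | CC1=CC[C@@]2(C)CCC(C(C)C)=C2C(=O)C1 | intermediate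
14 | (4R,8aR)-6,8a-dimethyl-3-(propan-2-yl)-1,2,4,5,8,8a-hexahydroazulen-4-ol, i.e. (1R,6R)-dauca-4,8-dien-6-ol | CC1=CC[C@@]2(C)CCC(C(C)C)=C2[C@H](O)C1 | intermediate
15 | (1R,4R,5S,6R)-4,5-epoxydauc-8-en-6-ol (4β,5β-oxirane, 6β-OH) | CC1=CC[C@@]2(C)CC[C@]3(C(C)C)O[C@]23[C@H](O)C1 | intermediate
16 | (1R,4R,5R)-4,5-epoxydauc-8-en-6-one (4β,5β-oxirane) | CC1=CC[C@@]2(C)CC[C@]3(C(C)C)O[C@]23C(=O)C1 | intermediate
17 | (1R,4R,5R)-4-hydroxydauc-8-en-6-one (4β-OH, 5α-H) | CC1=CC[C@@]2(C)CC[C@@](O)(C(C)C)[C@@H]2C(=O)C1 | intermediate
18 | (1R,4R,5S,6R)-dauc-8-ene-4,6-diol (4β,6β-diol, 5α-H) | CC1=CC[C@@]2(C)CC[C@@](O)(C(C)C)[C@@H]2[C@H](O)C1 | intermediate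
19 | 4-acetoxy-3-methoxybenzoic acid | COc1cc(C(O)=O)ccc1OC(C)=O | starting material
20 | (1R,4R,5S,6R)-4-hydroxydauc-8-en-6-yl 4-acetoxy-3-methoxybenzoate | COc1cc(C(=O)O[C@@H]2CC(C)=CC[C@@]3(C)CC[C@@](O)(C(C)C)[C@H]23)ccc1OC(C)=O | intermediate
21 | (1R,4R,5S,6R,8R,9S)-8,9-epoxy-4-hydroxydaucan-6-yl 4-acetoxy-3-methoxybenzoate | COc1cc(C(=O)O[C@@H]2C[C@@]3(C)O[C@H]3C[C@@]3(C)CC[C@@](O)(C(C)C)[C@H]23)ccc1OC(C)=O | intermediate
22 | (1R,4R,5S,6R,8R,9S)-8,9-epoxy-4-hydroxydaucan-6-yl 4-hydroxy-3-methoxybenzoate | COc1cc(C(=O)O[C@@H]2C[C@@]3(C)O[C@H]3C[C@@]3(C)CC[C@@](O)(C(C)C)[C@H]23)ccc1O | target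

Total step count: 14. Longest linear sequence: 13 steps (1 → 2 → 4 → 8 → 10 → 13 → 14 → 15 → 16 → 17 → 18 → 20 → 21 → 22); step 3 is a one-step side branch.

Steps most likely to fail

Step 4. The cyclopropane carries an alkoxy donor and an ester acceptor on adjacent carbons. If the methyl-inward boat is slower than heterolytic reopening of the C6–C8 bond, both cyclopropane centres scramble before the rearrangement and the enantiomeric purity of 8 erodes; closure of the same zwitterion to a cyclopentene is the companion side reaction. The fallback sets out from 4 and 6 and gives up the catalyst-to-C1 relay. Compound 6 is decomposed by achiral Rh2(OOct)4 in the presence of 4 in refluxing hexanes–toluene, so that the racemic cis-divinylcyclopropane F1 and its isomers equilibrate and rearrange as they form to the racemic hexahydroazulenone ester F2. The (8aR)-enantiomer is then separated by preparative chromatography on a chiral stationary phase, and the route is rejoined at 8.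

Step 10. Protonation of the samarium enolate at C5 may occur from the β-face, which is the less hindered one because the isopropyl group shields the α-face; this would give the cis-fused ketol. Base equilibration of a tertiary aldol invites retro-aldol cleavage or dehydration. The fallback sets out from 15 and comes back at 17, replacing steps 9 and 10. Compound 15 is treated with TMSOTf and 2,6-lutidine in CH2Cl2 at −78 → −40 °C, which silylates the C6 hydroxyl to give the epoxy silyl ether F3. Silyl activation of the oxirane then triggers a semipinacol-type 1,2-hydride shift (the non-aldol aldol manifold of 2,3-epoxy silyl ethers). Because hydroxyl and oxirane are syn, the C6 hydrogen lies anti to the C5–O bond and migrates to the α-face of C5 with inversion while C6 becomes the ketone, giving the 4-O-trimethylsilyl ketol F4. Citric acid in methanol removes the silyl group to give 17. The C5 configuration is then set by a stereospecific migration instead of an enolate protonation.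

Step 6. The tertiary allylic carbinol/enol ether pair may ionise prematurely during mesylation or hydride treatment, losing the masked ketone before the ester-derived oxygen has been removed; SN2′ hydride delivery is a second leak. The fallback sets out from 8 and comes back at 14, replacing steps 5 to 7. The organocerium addition of step 5 is quenched directly with 1 M HCl, so that carbinol ester 9 is transposed at once to the robust dienone ester F5, which is handled cold and without base because its C7 methylene is doubly activated. (S)-CBS reduction with catecholborane gives the (6R)-hydroxy ester F6, and iBu2AlH (CH2Cl2, −78 °C) reduces the ester to the allylic diol F7. MsCl with 2,4,6-collidine sulfonylates only the primary hydroxyl to give the mesylate F8, and LiBHEt3 displaces it to give 14.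

Further compounds
F1 | step 4 | racemic methyl 2-ethoxy-1-ethenyl-2-(2-methyl-5-oxocyclopent-1-en-1-yl)cyclopropane-1-carboxylate (ethenyl and cyclopentenyl cis) | CCO[C@]1(C[C@@]1(C=C)C(=O)OC)C1=C(C)CCC1=O.CCO[C@@]1(C[C@]1(C=C)C(=O)OC)C1=C(C)CCC1=O
F2 | step 4 | racemic methyl 4-ethoxy-8a-methyl-3-oxo-1,2,3,5,8,8a-hexahydroazulene-6-carboxylate | COC(=O)C1=CC[C@@]2(C)CCC(=O)C2=C(OCC)C1.COC(=O)C1=CC[C@]2(C)CCC(=O)C2=C(OCC)C1
F3 | step 10 | (1R,4R,5S,6R)-4,5-epoxy-6-(trimethylsilyloxy)dauc-8-ene | CC1=CC[C@@]2(C)CC[C@]3(C(C)C)O[C@]23[C@H](O[Si](C)(C)C)C1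
F4 | step 10 | (1R,4R,5R)-4-(trimethylsilyloxy)dauc-8-en-6-one | CC1=CC[C@@]2(C)CC[C@@](O[Si](C)(C)C)(C(C)C)[C@@H]2C(=O)C1
F5 | step 6 | methyl (8aR)-8a-methyl-4-oxo-3-(propan-2-yl)-1,2,4,5,8,8a-hexahydroazulene-6-carboxylate | COC(=O)C1=CC[C@@]2(C)CCC(C(C)C)=C2C(=O)C1
F6 | step 6 | methyl (4R,8aR)-4-hydroxy-8a-methyl-3-(propan-2-yl)-1,2,4,5,8,8a-hexahydroazulene-6-carboxylate | COC(=O)C1=CC[C@@]2(C)CCC(C(C)C)=C2[C@H](O)C1
F7 | step 6 | (4R,8aR)-6-(hydroxymethyl)-8a-methyl-3-(propan-2-yl)-1,2,4,5,8,8a-hexahydroazulen-4-ol | OCC1=CC[C@@]2(C)CCC(C(C)C)=C2[C@H](O)C1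
F8 | step 6 | primary methanesulfonate of F7 | CS(=O)(=O)OCC1=CC[C@@]2(C)CCC(C(C)C)=C2[C@H](O)C1
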